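**Retrosynthetic overview** (labdane numbering: ring A = C1–C5, C10; ring B = C5–C10; C17 = exocyclic methylene carbon; C18/C19 = methyl/carboxyl on C4; C20 = methyl on C10)
1. The caffeate is made last by Knoevenagel–Doebner condensation of the C15 malonic half ester with 3,4-dihydroxybenzaldehyde; the C19 acid is unveiled from its methyl ester just before.
2. C8=C17 and the C9–H centre come from a C8-formyl C8=C9 enal by reductive 1,3-transposition; the enal comes from a C9 ketone plus the side-chain organolithium (C11–C16, from (R)-methyl hydrogen 3-methylglutarate) by alkylative carbonyl transposition.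
3. Ring A is annulated onto ring B in one pot from a ring B keto ester, 1-chloro-3-iodopropane and iodomethane, which forms C1–C10 and C3–C4 (and C10–C20).
4. Enabling feature: the quaternary carbons C4 and C10 of ring A each lie alpha to a carbonyl-level carbon (C19; C9 when held as a ketone) and are joined through the single methine C5, so the C4–C5–C10 edge is a latent bis-enolate, while C1–C2–C3 are three unsubstituted methylenes; C17 is carried on C8 as an alkoxymethylene group that leaves C10 as the only enolisable ketone position.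
5. Ring order: ring B is bought (cyclohex-2-enone; C5 set by asymmetric Michael addition), ring A is closed in step 5.

Key step: step 5

Assumption: the facial sense of the binaphtholate-catalysed Michael addition with dimethyl methylmalonate is taken to follow that of the parent malonate additions to cyclohex-2-enone; if it is opposite, the enantiomeric ligand is used and nothing else changes.

**Step 1**
Reactants: 1 cyclohex-2-en-1-one; 2 dimethyl 2-methylpropanedioate
Product: 3 dimethyl 2-methyl-2-[(1S)-3-oxocyclohexyl]propanedioate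
Conditions: AlLi[(S)-1,1'-bi-2-naphtholate]2 (10 mol%), KOt-Bu (9 mol%), 4 Å molecular sieves, THF, 25 °C
Reagents that add atoms: none
Why: Heterobimetallic (Lewis acid/Brønsted base) asymmetric Michael addition, in which the aluminate binds the enone and the malonate enolate is delivered to one enantiotopic face of the β-carbon, should set C5 as the only stereocentre.

**Step 2**
Reactants: 3 dimethyl 2-methyl-2-[(1S)-3-oxocyclohexyl]propanedioate
Product: 4 methyl 2-[(1S)-3-oxocyclohexyl]propanoate (both epimers at the propanoate carbon)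
Conditions: LiCl, H2O, DMSO, 160 °C
Reagents that add atoms: none
Why: Krapcho demethoxycarbonylation removes one ester of the quaternary malonate; the new propanoate centre forms as a mixture that is erased later by enolisation, and C5 is untouched.

**Step 3**
Reactants: 4 methyl 2-[(1S)-3-oxocyclohexyl]propanoate
Product: 5 methyl 2-[(1S,4Z)-4-(hydroxymethylidene)-3-oxocyclohexyl]propanoate
Conditions: HCO2Et, NaH, EtOH (cat.), THF, 0 to 25 °C; then 1 M HCl
Reagents that add atoms: ethyl formate, CCOC=O
Why: Crossed Claisen formylation under thermodynamic control should go to the ketone α-methylene remote from the C5 branch (C8) and stop at the stable enolate of the β-keto aldehyde, leaving the less acidic ester alone; no stereocentre is set.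

**Step 4**
Reactants: 5 methyl 2-[(1S,4Z)-4-(hydroxymethylidene)-3-oxocyclohexyl]propanoate
Product: 6 methyl 2-[(1S,4E)-3-oxo-4-[(propan-2-yloxy)methylidene]cyclohexyl]propanoate
Conditions: i-PrI, K2CO3, acetone, 56 °C
Reagents that add atoms: 2-iodopropane, CC(C)I
Why: O-Alkylation of the β-keto aldehyde enolate with a secondary iodide gives the isopropoxymethylene (vinylogous ester) blocking group, which carries C17 and leaves C10 as the only enolisable ketone position; the enol ether geometry is of no consequence.

**Step 5**
Reactants: 6 methyl 2-[(1S,4E)-3-oxo-4-[(propan-2-yloxy)methylidene]cyclohexyl]propanoate; 7 1-chloro-3-iodopropane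
Product: 10 methyl (1S,4aS,6E,8aS)-1,4a-dimethyl-5-oxo-6-[(propan-2-yloxy)methylidene]decahydronaphthalene-1-carboxylate, via chloropropyl keto ester 8 (not isolated), via bicyclic lithium enolate 9 (not isolated)
Conditions: LiN(iPr)2 (1.05 equiv), THF, −78 °C; 7, DMPU, −78 to 0 °C; LiN(iPr)2 (2.2 equiv), −78 to 25 °C; MeI, −78 to 0 °C
Reagents that add atoms: iodomethane, CI
Why: A Stork–Danheiser-type kinetic enolate of the vinylogous ester, formed at C10 because the C8 alkoxymethylene group leaves no other acidic ketone position, displaces iodide from 7 (bond C1–C10); a second charge of base gives the C10/C4 bis-enolate, whose more basic ester enolate displaces chloride to close ring A (bond C3–C4), and the ketone enolate that remains is methylated at C10. The closest known chemistry is α′-alkylation of blocked ketones combined with intramolecular ester enolate alkylation, that is a [3+3] annulation of a δ-keto ester with a 1,3-dihalide. Ring A closes in the 6-(enolexo)-exo-tet mode. C4 is set in the ring closure, where allylic 1,3-strain keeps H5 in the plane of the tetrasubstituted ester enolate and the tether can reach C4 only from the face that carries C10, so the ester ends cis to H5; C10 is set in the methylation, where ring B holds C6 in the enolate plane, the C18 methyl is therefore axial and 1,3 to C10 on ring A, and iodomethane should enter on the opposite face, cis to H5, giving the cis ring fusion. The epimers at C10 in 8 and at the propanoate carbon of 6, and both enol ether geometries, pass through planar enolates and should converge on one diastereomer governed by C5 alone. The step needs C10 to react before C4 and carbon before oxygen, which the acidity gap between the α′-methylene and the tertiary ester C–H, the iodide–chloride reactivity gap, the lithium counter-ion and the four-membered-ring alternative for the C10 carbon are expected to secure.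

**Step 6**
Reactants: 11 (3R)-5-methoxy-3-methyl-5-oxopentanoic acid
Product: 12 methyl (3R)-5-hydroxy-3-methylpentanoate
Conditions: BH3·SMe2, THF, 0 to 25 °C; then H2O
Reagents that add atoms: none
Why: Chemoselective borane reduction of a carboxylic acid in the presence of a methyl ester (acyloxyborane pathway); the stereocentre is not involved.

**Step 7**
Reactants: 12 methyl (3R)-5-hydroxy-3-methylpentanoate
Product: 13 methyl (3R)-5-[(tert-butyldimethylsilyl)oxy]-3-methylpentanoate
Conditions: TBSCl, imidazole, DMF, 25 °C
Reagents that add atoms: tert-butyldimethylsilyl chloride, CC(C)(C)[Si](C)(C)Cl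
Why: Imidazole-promoted silylation masks the primary alcohol for the later halogen–lithium exchange and prevents lactonisation; no stereochemical change.

**Step 8**
Reactants: 13 methyl (3R)-5-[(tert-butyldimethylsilyl)oxy]-3-methylpentanoate
Product: 14 (3S)-5-[(tert-butyldimethylsilyl)oxy]-3-methylpentan-1-ol
Conditions: LiAlH4, THF, 0 °C; then H2O
Reagents that add atoms: none
Why: Hydride reduction of the ester to the primary alcohol with the silyl ether intact; the descriptor changes only because the substituent priorities change.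

**Step 9**
Reactants: 14 (3S)-5-[(tert-butyldimethylsilyl)oxy]-3-methylpentan-1-ol
Product: 15 tert-butyl{[(3R)-5-iodo-3-methylpentyl]oxy}dimethylsilane
Conditions: I2, PPh3, imidazole, CH2Cl2, 0 to 25 °C
Reagents that add atoms: iodine, II
Why: Appel-type iodination converts the primary alcohol into the iodide by SN2 at a non-stereogenic carbon.

**Step 10**
Reactants: 10 methyl (1S,4aS,6E,8aS)-1,4a-dimethyl-5-oxo-6-[(propan-2-yloxy)methylidene]decahydronaphthalene-1-carboxylate; 15 tert-butyl{[(3R)-5-iodo-3-methylpentyl]oxy}dimethylsilane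
Product: 18 methyl (1S,4aS,8aS)-6-formyl-5-[(3S)-5-hydroxy-3-methylpentyl]-1,4a-dimethyl-1,2,3,4,4a,7,8,8a-octahydronaphthalene-1-carboxylate, via alkyllithium 16 (not isolated), via tertiary lithium alkoxide 17 (not isolated)
Conditions: 15, t-BuLi (2.1 equiv per 15), Et2O, −78 °C; then 10, THF, −78 to 0 °C; then 2 M HCl, THF, 25 °C
Reagents that add atoms: water, O
Why: Stork–Danheiser-type alkylative carbonyl transposition: the alkyllithium from halogen–lithium exchange adds 1,2 to the non-enolisable C9 carbonyl, and aqueous acid ionises the tertiary allylic alcohol to the oxocarbenium ion, hydrolyses it to the C8=C9 enal and removes the silyl ether; the C9 carbinol centre is destroyed and C13 comes from 15.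

**Step 11**
Reactants: 18 methyl (1S,4aS,8aS)-6-formyl-5-[(3S)-5-hydroxy-3-methylpentyl]-1,4a-dimethyl-1,2,3,4,4a,7,8,8a-octahydronaphthalene-1-carboxylate
Product: 19 methyl (1S,4aS,8aS)-5-[(3S)-5-hydroxy-3-methylpentyl]-1,4a-dimethyl-6-[(E)-{2-[(4-methylphenyl)sulfonyl]hydrazinylidene}methyl]-1,2,3,4,4a,7,8,8a-octahydronaphthalene-1-carboxylate
Conditions: TsNHNH2, EtOH, 40 °C
Reagents that add atoms: 4-methylbenzenesulfonohydrazide, Cc1ccc(cc1)S(=O)(=O)NN
Why: Condensation of the aldehyde with the sulfonyl hydrazide gives the α,β-unsaturated tosylhydrazone; no stereocentre is formed.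

**Step 12**
Reactants: 19 the tosylhydrazone of 18
Product: 21 methyl (1S,4aR,5R,8aS)-5-[(3S)-5-hydroxy-3-methylpentyl]-1,4a-dimethyl-6-methylidenedecahydronaphthalene-1-carboxylate, via allylic diazene 20 (not isolated)
Conditions: catecholborane (3 equiv), CHCl3, 0 °C; then NaOAc·3H2O, 60 °C
Reagents that add atoms: none
Why: Reductive 1,3-transposition of an unsaturated tosylhydrazone: hydride reduces C=N, loss of sulfinate gives the allylic diazene, and its retro-ene loss of N2 moves the double bond to C8=C17 and should deliver hydrogen to C9 on the face away from the pseudoaxial C1 methylene of ring A, cis to the C10 methyl, which sets C9.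

**Step 13**
Reactants: 21 methyl (1S,4aR,5R,8aS)-5-[(3S)-5-hydroxy-3-methylpentyl]-1,4a-dimethyl-6-methylidenedecahydronaphthalene-1-carboxylate
Product: 22 (1S,4aR,5R,8aS)-5-[(3S)-5-hydroxy-3-methylpentyl]-1,4a-dimethyl-6-methylidenedecahydronaphthalene-1-carboxylic acid
Conditions: n-PrSLi, HMPA, 25 °C; then 1 M HCl
Reagents that add atoms: none
Why: SN2 demethylation by thiolate in a dipolar aprotic solvent cleaves the hindered axial methyl ester at the methyl carbon instead of the shielded carbonyl; alkene and stereocentres are untouched.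

**Step 14**
Reactants: 22 the hydroxy acid; 23 2,2-dimethyl-1,3-dioxane-4,6-dione
Product: 24 (1S,4aR,5R,8aS)-5-[(3S)-5-[(carboxyacetyl)oxy]-3-methylpentyl]-1,4a-dimethyl-6-methylidenedecahydronaphthalene-1-carboxylic acid
Conditions: toluene, 100 °C
Reagents that add atoms: none
Why: Thermal ring-opening of Meldrum's acid by the primary alcohol gives the malonic half ester with loss of acetone; the hindered tertiary C19 acid should not compete.

**Step 15**
Reactants: 24 the malonic half ester; 25 3,4-dihydroxybenzaldehyde
Product: 26 (1S,4aR,5R,8aS)-5-[(3S)-5-{[(2E)-3-(3,4-dihydroxyphenyl)prop-2-enoyl]oxy}-3-methylpentyl]-1,4a-dimethyl-6-methylidenedecahydronaphthalene-1-carboxylic acid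
Conditions: pyridine, piperidine (cat.), 50 °C, under argon
Reagents that add atoms: none
Why: Knoevenagel–Doebner condensation of the half ester with the aldehyde followed by decarboxylation should give the E-cinnamate directly, with the free catechol and the C19 acid tolerated.

**Compound list**
1 | cyclohex-2-en-1-one | O=C1C=CCCC1 | starting material
2 | dimethyl 2-methylpropanedioate | COC(=O)C(C)C(=O)OC | starting material
3 | dimethyl 2-methyl-2-[(1S)-3-oxocyclohexyl]propanedioate | C1CC[C@H](C(C)(C(=O)OC)C(=O)OC)CC1=O | intermediate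
4 | methyl 2-[(1S)-3-oxocyclohexyl]propanoate (both epimers at the propanoate carbon) | C1CC[C@H](C(C)C(=O)OC)CC1=O | intermediate
5 | methyl 2-[(1S,4Z)-4-(hydroxymethylidene)-3-oxocyclohexyl]propanoate | O/C=C1/CC[C@H](C(C)C(=O)OC)CC1=O | intermediate
6 | methyl 2-[(1S,4E)-3-oxo-4-[(propan-2-yloxy)methylidene]cyclohexyl]propanoate | CC(C)O/C=C1\CC[C@H](C(C)C(=O)OC)CC1=O | intermediate
7 | 1-chloro-3-iodopropane | ClCCCI | starting material
8 | methyl 2-[(1S,4E)-2-(3-chloropropyl)-3-oxo-4-[(propan-2-yloxy)methylidene]cyclohexyl]propanoate (both epimers at ring C2) | CC(C)O/C=C1\CC[C@H](C(C)C(=O)OC)C(CCCCl)C1=O | intermediate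
9 | C4a–C5 lithium enolate of methyl (1S,8aS)-1-methyl-5-oxo-6-[(E)-(propan-2-yloxy)methylidene]decahydronaphthalene-1-carboxylate | CC(C)O/C=C1\CC[C@H]2C(CCC[C@]2(C)C(=O)OC)=C1O[Li] | intermediate
10 | methyl (1S,4aS,6E,8aS)-1,4a-dimethyl-5-oxo-6-[(propan-2-yloxy)methylidene]decahydronaphthalene-1-carboxylate | CC(C)O/C=C1\CC[C@H]2[C@](C)(CCC[C@]2(C)C(=O)OC)C1=O | intermediate
11 | (3R)-5-methoxy-3-methyl-5-oxopentanoic acid ((R)-methyl hydrogen 3-methylglutarate) | COC(=O)C[C@H](C)CC(=O)O | starting material
12 | methyl (3R)-5-hydroxy-3-methylpentanoate | COC(=O)C[C@H](C)CCO | intermediate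
13 | methyl (3R)-5-[(tert-butyldimethylsilyl)oxy]-3-methylpentanoate | COC(=O)C[C@H](C)CCO[Si](C)(C)C(C)(C)C | intermediate
14 | (3S)-5-[(tert-butyldimethylsilyl)oxy]-3-methylpentan-1-ol | OCC[C@H](C)CCO[Si](C)(C)C(C)(C)C | intermediate
15 | tert-butyl{[(3R)-5-iodo-3-methylpentyl]oxy}dimethylsilane | ICC[C@H](C)CCO[Si](C)(C)C(C)(C)C | intermediate
16 | {(3S)-5-[(tert-butyldimethylsilyl)oxy]-3-methylpentyl}lithium | [Li]CC[C@H](C)CCO[Si](C)(C)C(C)(C)C | intermediate
17 | lithium alkoxide of methyl (1S,4aS,6E,8aS)-5-{(3S)-5-[(tert-butyldimethylsilyl)oxy]-3-methylpentyl}-5-hydroxy-1,4a-dimethyl-6-[(propan-2-yloxy)methylidene]decahydronaphthalene-1-carboxylate (either configuration at the carbinol carbon) | CC(C)O/C=C1\CC[C@H]2[C@](C)(CCC[C@]2(C)C(=O)OC)C1(O[Li])CC[C@H](C)CCO[Si](C)(C)C(C)(C)C | intermediate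
18 | methyl (1S,4aS,8aS)-6-formyl-5-[(3S)-5-hydroxy-3-methylpentyl]-1,4a-dimethyl-1,2,3,4,4a,7,8,8a-octahydronaphthalene-1-carboxylate | O=CC=1CC[C@H]2[C@](C)(CCC[C@]2(C)C(=O)OC)C=1CC[C@H](C)CCO | intermediate
19 | methyl (1S,4aS,8aS)-5-[(3S)-5-hydroxy-3-methylpentyl]-1,4a-dimethyl-6-[(E)-{2-[(4-methylphenyl)sulfonyl]hydrazinylidene}methyl]-1,2,3,4,4a,7,8,8a-octahydronaphthalene-1-carboxylate | Cc1ccc(cc1)S(=O)(=O)N/N=C/C=1CC[C@H]2[C@](C)(CCC[C@]2(C)C(=O)OC)C=1CC[C@H](C)CCO | intermediate
20 | methyl (1S,4aS,8aS)-6-(diazenylmethyl)-5-[(3S)-5-hydroxy-3-methylpentyl]-1,4a-dimethyl-1,2,3,4,4a,7,8,8a-octahydronaphthalene-1-carboxylate | N=NCC=1CC[C@H]2[C@](C)(CCC[C@]2(C)C(=O)OC)C=1CC[C@H](C)CCO | intermediate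
21 | methyl (1S,4aR,5R,8aS)-5-[(3S)-5-hydroxy-3-methylpentyl]-1,4a-dimethyl-6-methylidenedecahydronaphthalene-1-carboxylate | C=C1CC[C@H]2[C@](C)(CCC[C@]2(C)C(=O)OC)[C@@H]1CC[C@H](C)CCO | intermediate
22 | (1S,4aR,5R,8aS)-5-[(3S)-5-hydroxy-3-methylpentyl]-1,4a-dimethyl-6-methylidenedecahydronaphthalene-1-carboxylic acid | C=C1CC[C@H]2[C@](C)(CCC[C@]2(C)C(=O)O)[C@@H]1CC[C@H](C)CCO | intermediate
23 | 2,2-dimethyl-1,3-dioxane-4,6-dione (Meldrum's acid) | CC1(C)OC(=O)CC(=O)O1 | starting material
24 | (1S,4aR,5R,8aS)-5-[(3S)-5-[(carboxyacetyl)oxy]-3-methylpentyl]-1,4a-dimethyl-6-methylidenedecahydronaphthalene-1-carboxylic acid | C=C1CC[C@H]2[C@](C)(CCC[C@]2(C)C(=O)O)[C@@H]1CC[C@H](C)CCOC(=O)CC(=O)O | intermediate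
25 | 3,4-dihydroxybenzaldehyde | O=Cc1ccc(O)c(O)c1 | starting material
26 | (1S,4aR,5R,8aS)-5-[(3S)-5-{[(2E)-3-(3,4-dihydroxyphenyl)prop-2-enoyl]oxy}-3-methylpentyl]-1,4a-dimethyl-6-methylidenedecahydronaphthalene-1-carboxylic acid | C=C1CC[C@H]2[C@](C)(CCC[C@]2(C)C(=O)O)[C@@H]1CC[C@H](C)CCOC(=O)/C=C/c1ccc(O)c(O)c1 | target

**Step count and risks**
Total step count: 15. Longest linear sequence: 11 steps (steps 1–5 and 10–15); the side-chain branch (steps 6–9) joins at step 10.

Step 5 is the step most likely to fail. The processes that could go wrong are ring closure through the oxygen of the C10 enolate (a six-membered enol ether) in place of closure through C4, incomplete ring closure before the methylation, and attack of iodomethane on the wrong face of C10. The fallback sets out from 6 and builds ring A stepwise, with both C10 substituents installed before the ring is closed, so that no ketone enolate is present during ring closure and C10 is set by the usual anti rule of enolate alkylation. Kinetic α′-alkylation of 6 with 7 gives 8, now isolated. A second deprotonation and iodomethane, which should enter anti to the pseudoaxial C5 branch, give methyl 2-[(1R,2S,4E)-2-(3-chloropropyl)-2-methyl-3-oxo-4-[(propan-2-yloxy)methylidene]cyclohexyl]propanoate F1. Finkelstein exchange (NaI, acetone) gives the corresponding iodide F2. KN(SiMe3)2 in THF then forms the ester enolate, now the only enolate possible, which closes ring A on the iodide under the same allylic-strain control and comes back to the route at 10.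

Step 12 is the second risk: hydrogen transfer to C9 could show poor facial selectivity, since the diazene can swing to either face of the C8=C9 bond. The fallback sets out from 18 and puts C9 under thermodynamic control. Baeyer–Villiger oxidation of the enal (mCPBA, NaHCO3, CH2Cl2; vinyl migration) gives methyl (1S,4aS,8aS)-6-(formyloxy)-5-[(3S)-5-hydroxy-3-methylpentyl]-1,4a-dimethyl-1,2,3,4,4a,7,8,8a-octahydronaphthalene-1-carboxylate F3. Methanolysis with K2CO3 gives the C8 ketone methyl (1S,4aS,5S,8aS)-5-[(3S)-5-hydroxy-3-methylpentyl]-1,4a-dimethyl-6-oxodecahydronaphthalene-1-carboxylate F4, in which C9 should equilibrate to the equatorial side chain, the required configuration. Wittig methylenation (Ph3P=CH2 in excess, THF) then comes back to the route at 21.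

Step 1 is the third risk: addition of the α-substituted malonate could be slow or poorly enantioselective. The fallback sets out from 1 and uses the parent donor, dimethyl malonate, with the same catalyst class to give dimethyl 2-[(1S)-3-oxocyclohexyl]propanedioate F5. Selective C-methylation of the malonate C–H (K2CO3, MeI, acetone), which leaves the ketone α-positions alone, comes back to the route at 3.

**Further compounds**
F1 | step 5 | methyl 2-[(1R,2S,4E)-2-(3-chloropropyl)-2-methyl-3-oxo-4-[(propan-2-yloxy)methylidene]cyclohexyl]propanoate | CC(C)O/C=C1\CC[C@H](C(C)C(=O)OC)[C@](C)(CCCCl)C1=O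
F2 | step 5 | methyl 2-[(1R,2S,4E)-2-(3-iodopropyl)-2-methyl-3-oxo-4-[(propan-2-yloxy)methylidene]cyclohexyl]propanoate | CC(C)O/C=C1\CC[C@H](C(C)C(=O)OC)[C@](C)(CCCI)C1=O
F3 | step 12 | methyl (1S,4aS,8aS)-6-(formyloxy)-5-[(3S)-5-hydroxy-3-methylpentyl]-1,4a-dimethyl-1,2,3,4,4a,7,8,8a-octahydronaphthalene-1-carboxylate | O=COC=1CC[C@H]2[C@](C)(CCC[C@]2(C)C(=O)OC)C=1CC[C@H](C)CCO
F4 | step 12 | methyl (1S,4aS,5S,8aS)-5-[(3S)-5-hydroxy-3-methylpentyl]-1,4a-dimethyl-6-oxodecahydronaphthalene-1-carboxylate | O=C1CC[C@H]2[C@](C)(CCC[C@]2(C)C(=O)OC)[C@@H]1CC[C@H](C)CCO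
F5 | step 1 | dimethyl 2-[(1S)-3-oxocyclohexyl]propanedioate | C1CC[C@H](C(C(=O)OC)C(=O)OC)CC1=O
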